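**Retrosynthetic overview**
- Labels: ring A (trihydroxy ring) has a1 C‑butyryl, a2 OH, a3 CH3, a4 OH, a5 CH2 bridge, a6 OH; ring B (methoxy ring) has b1 bridge, b2 OH, b3 CH3, b4 OCH3, b5 butyryl, b6 OH.
- Feature used: the oxygens on a2, a4 and a6 of ring A all end as free hydroxyls, so ring A can be built de novo by benzannulation on a four‑membered ring that already carries finished ring B. The a4 oxygen comes from a ketene carbonyl, the a2 oxygen from a siloxyalkyne and the a6 oxygen from an alkoxyalkyne.
- Disconnections: a1–acyl last (Friedel–Crafts); then a3–a4 and a1–a2 (ring A) to a 3‑benzyloxy‑4‑(arylmethyl)cyclobutenone plus 1‑(triisopropylsiloxy)propyne; the cyclobutenone to an arylmethylketene plus benzyloxyethyne.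
- Ring B is the ring of 2,4,6‑trihydroxytoluene, dressed in the order CHO (b1), O‑methyl on the hydroxyl para to CHO (b4), butyryl on the last free carbon (b5), benzyl (b2, b6); CHO is then homologated to CH2CH2COCl.
- Ring order: ring B (bought), cyclobutenone, ring A.

Key step: step 10

Remark: the target has no stereocentre; the single stereocentres met on the way (in the cyclobutenones) are racemic and are erased in the key step.

**Step 1**
Reactants: 1 2,4,6-trihydroxytoluene
Product: 3 2,4,6-trihydroxy-3-methylbenzaldehyde, via aryl iminium chloride 2 (not isolated)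
Conditions: POCl3 (1.1 equiv), DMF, EtOAc, 0 °C to rt; then H2O, 50 °C
Reagents that add atoms: N,N-dimethylformamide CN(C)C=O; water O
Why: Vilsmeier–Haack formylation of the very electron-rich triol at one of its two equivalent free carbons; the iminium group of 2 deactivates the ring against a second attack until hydrolysis releases the aldehyde.

**Step 2**
Reactants: 3 2,4,6-trihydroxy-3-methylbenzaldehyde
Product: 4 2,6-dihydroxy-4-methoxy-3-methylbenzaldehyde
Conditions: MeI (1.05 equiv), K2CO3 (1.0 equiv), DMF, 0 °C to rt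
Reagents that add atoms: iodomethane CI
Why: Williamson O-methylation should take the hydroxyl para to the formyl group, the most acidic one (vinylogous acid) and the only one that cannot chelate the formyl oxygen, as is usual for 2,4,6-trihydroxyaryl carbonyl compounds given one equivalent of alkylating agent.

**Step 3**
Reactants: 4 2,6-dihydroxy-4-methoxy-3-methylbenzaldehyde; 5 butanoyl chloride
Product: 6 3-butanoyl-2,6-dihydroxy-4-methoxy-5-methylbenzaldehyde
Conditions: TiCl4 (3 equiv), CH2Cl2, 0 °C to rt; aq. HCl work-up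
Reagents that add atoms: none
Why: Friedel–Crafts acylation at the only unsubstituted ring carbon, which is activated by an ortho hydroxyl, an ortho methoxy and a para hydroxyl and lies meta to the formyl group, as in the second acylation of acylphloroglucinols; TiCl4 is chosen over AlCl3 so that the methyl ether is not cleaved.

**Step 4**
Reactants: 6 3-butanoyl-2,6-dihydroxy-4-methoxy-5-methylbenzaldehyde
Product: 7 2,6-bis(benzyloxy)-3-butanoyl-4-methoxy-5-methylbenzaldehyde
Conditions: BnBr (2.5 equiv), K2CO3, DMF, 60 °C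
Reagents that add atoms: benzyl bromide BrCc1ccccc1
Why: Williamson etherification of both chelated phenols with excess benzyl bromide; the ring has no free carbon and O-alkylation is favoured in the dipolar aprotic medium.

**Step 5**
Reactants: 7 2,6-bis(benzyloxy)-3-butanoyl-4-methoxy-5-methylbenzaldehyde
Product: 10 3-[2,6-bis(benzyloxy)-3-butanoyl-4-methoxy-5-methylphenyl]propanoic acid, via arylidene Meldrum's acid 8 (not isolated), via benzyl Meldrum's acid 9 (not isolated)
Conditions: Meldrum's acid, HCO2H–Et3N, 95 °C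
Reagents that add atoms: Meldrum's acid CC1(C)OC(=O)CC(=O)O1; water O
Why: One-pot reductive Knoevenagel homologation in which condensation gives 8, formate reduces it by conjugate hydride transfer to 9, and the hot medium hydrolyses and decarboxylates 9 to the propanoic acid; benzyl ethers and the hindered aryl ketone are untouched because no hydrogenation catalyst is used.

**Step 6**
Reactants: 10 3-[2,6-bis(benzyloxy)-3-butanoyl-4-methoxy-5-methylphenyl]propanoic acid
Product: 11 3-[2,6-bis(benzyloxy)-3-butanoyl-4-methoxy-5-methylphenyl]propanoyl chloride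
Conditions: (COCl)2, cat. DMF, CH2Cl2, 0 °C to rt; used crude at once
Reagents that add atoms: oxalyl chloride O=C(Cl)C(=O)Cl
Why: Acid chloride formation through the chloroiminium species from oxalyl chloride and catalytic DMF under cold, neutral conditions; immediate use keeps the chloride from lactonising onto an ortho benzyl ether.

**Step 7**
Reactants: 12 benzyl alcohol; 13 trichloroethylene
Product: 16 (benzyloxy)ethyne, via (E)-benzyl 1,2-dichlorovinyl ether 14 (not isolated), via lithium (benzyloxy)ethynide 15 (not isolated)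
Conditions: KH, THF, 0 °C, then 13, −50 °C to rt; n-BuLi (2.4 equiv), −78 to −40 °C; cold H2O; kept as a cold dried solution
Reagents that add atoms: none
Why: Greene-type alkynyl ether synthesis in which the alkoxide adds anti to dichloroacetylene formed from trichloroethylene (E vinyl ether), n-BuLi eliminates HCl and exchanges the remaining chlorine for lithium, and protonation gives the ynol ether; it is kept cold because benzyl alkynyl ethers undergo sigmatropic rearrangement on warming.

**Step 8**
Reactants: 11 3-[2,6-bis(benzyloxy)-3-butanoyl-4-methoxy-5-methylphenyl]propanoyl chloride; 16 (benzyloxy)ethyne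
Product: 18 rac-3-(benzyloxy)-4-{[2,6-bis(benzyloxy)-3-butanoyl-4-methoxy-5-methylphenyl]methyl}cyclobut-2-en-1-one, via arylmethylketene 17 (not isolated)
Conditions: Et3N, 16 (3 equiv), CH2Cl2, 0 °C to rt, slow addition of 11
Reagents that add atoms: none
Why: Dehydrochlorination gives aldoketene 17, which undergoes [2+2] cycloaddition with the ynol ether, the unsubstituted alkyne carbon bonding to the ketene carbonyl carbon (ketene–alkoxyalkyne cyclobutenone synthesis); the new C4 stereocentre forms racemic, which is immaterial, and the double bond cannot migrate by enolisation because the dienolate would be a cyclobutadiene.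

**Step 9**
Reactants: 19 ethyl acetate
Product: 22 triisopropyl(prop-1-yn-1-yloxy)silane, via lithium dibromoenolate 20 (not isolated), via lithium ynolate 21 (not isolated)
Conditions: CH2Br2, lithium 2,2,6,6-tetramethylpiperidide, THF, −78 °C; LiN(SiMe3)2, then n-BuLi, −78 °C to rt; i-Pr3SiCl, −78 °C to rt
Reagents that add atoms: dibromomethane BrCBr; chlorotriisopropylsilane CC(C)[Si](Cl)(C(C)C)C(C)C
Why: Kowalski ester homologation stopped at the ynolate: acylation of LiCHBr2 and deprotonation give 20, bromine–lithium exchange triggers 1,2-methyl migration to 21, and the bulky silyl chloride traps it on oxygen.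

**Step 10**
Reactants: 18 rac-3-(benzyloxy)-4-{[2,6-bis(benzyloxy)-3-butanoyl-4-methoxy-5-methylphenyl]methyl}cyclobut-2-en-1-one; 22 triisopropyl(prop-1-yn-1-yloxy)silane
Product: 26 1-[2,4-bis(benzyloxy)-3-{[6-(benzyloxy)-2-hydroxy-3-methyl-4-(triisopropylsilyloxy)phenyl]methyl}-6-methoxy-5-methylphenyl]butan-1-one, via vinylketene 23 (not isolated), via vinylcyclobutenone 24 (not isolated), via dienylketene 25 (not isolated)
Conditions: 22 (2 equiv), toluene, 110 °C, sealed tube, argon
Reagents that add atoms: none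
Why: Danheiser benzannulation: on heating, 18 opens by reversible 4π electrocyclic cleavage of its C1–C4 bond to the (benzyloxy)vinylketene 23, the arylmethyl group turning outward so that no 1,5-hydrogen shift can intervene. The nucleophilic methyl-bearing carbon of siloxyalkyne 22 attacks the ketene carbonyl carbon and the oxygen-bearing alkyne carbon bonds to the ketene alpha carbon ([2+2]), giving 24 with the new bonds a3–a4 and a1–a2. 24 opens (4π) to dienylketene 25, which closes ring A by disrotatory 6π electrocyclisation between the ketene carbon a4 and the terminal carbon a5, and tautomerisation gives phenol 26. The closest known chemistry is the benzannulation of cyclobutenones with siloxyalkynes and the thermal formation of phloroglucinol diethers from alkynyl ethers by way of 3-alkoxycyclobutenones. No stereocentre is formed and the racemic centre of 18 is erased on ring opening. The step needs regiocontrol in the [2+2] event so that the methyl group lies between two oxygens, and the polarity of the ynol silyl ether (beta carbon nucleophilic) against the electrophilic ketene carbon secures it, while the ketone and ethers of ring B are inert to neutral heat.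

**Step 11**
Reactants: 26 1-[2,4-bis(benzyloxy)-3-{[6-(benzyloxy)-2-hydroxy-3-methyl-4-(triisopropylsilyloxy)phenyl]methyl}-6-methoxy-5-methylphenyl]butan-1-one
Product: 27 1-[2,4-bis(benzyloxy)-3-{[6-(benzyloxy)-2,4-dihydroxy-3-methylphenyl]methyl}-6-methoxy-5-methylphenyl]butan-1-one
Conditions: Bu4NF, AcOH, THF, 0 °C
Reagents that add atoms: none
Why: Fluoride-induced cleavage of the aryl silyl ether, buffered with acetic acid so that the electron-rich resorcinol is not left as its phenoxide; benzyl ethers and ketone are inert.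

**Step 12**
Reactants: 27 1-[2,4-bis(benzyloxy)-3-{[6-(benzyloxy)-2,4-dihydroxy-3-methylphenyl]methyl}-6-methoxy-5-methylphenyl]butan-1-one
Product: 28 1-[2,4-dihydroxy-6-methoxy-5-methyl-3-[(2,4,6-trihydroxy-3-methylphenyl)methyl]phenyl]butan-1-one
Conditions: H2 (1 atm), 10% Pd/C, EtOAc–MeOH, rt
Reagents that add atoms: none
Why: Hydrogenolysis of the three benzyl ethers on palladium; the hydrogen-bonded aryl ketone and the diarylmethane should not be reduced under these mild conditions.

**Step 13**
Reactants: 28 1-[2,4-dihydroxy-6-methoxy-5-methyl-3-[(2,4,6-trihydroxy-3-methylphenyl)methyl]phenyl]butan-1-one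
Product: 29 1-[3-[(3-butanoyl-2,4,6-trihydroxy-5-methylphenyl)methyl]-2,4-dihydroxy-6-methoxy-5-methylphenyl]butan-1-one (CNP0183860.0)
Conditions: butanoic acid (1.2 equiv), BF3·OEt2 (as solvent), 70 °C, argon; then aq. NaOAc
Reagents that add atoms: butanoic acid CCCC(=O)O
Why: Friedel–Crafts acylation promoted by BF3 at a1, the only unsubstituted aromatic carbon in the molecule, flanked by two hydroxyls; O-acyl intermediates should migrate to carbon by Fries rearrangement and ring B has no free position.

**Compound list**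
1 | 2,4,6-trihydroxytoluene | Cc1c(O)cc(O)cc1O | starting material
2 | (2,4,6-trihydroxy-3-methylbenzylidene)dimethylammonium chloride | C[N+](C)=Cc1c(O)cc(O)c(C)c1O.[Cl-] | intermediate
3 | 2,4,6-trihydroxy-3-methylbenzaldehyde | O=Cc1c(O)cc(O)c(C)c1O | intermediate
4 | 2,6-dihydroxy-4-methoxy-3-methylbenzaldehyde | O=Cc1c(O)cc(OC)c(C)c1O | intermediate
5 | butanoyl chloride | CCCC(=O)Cl | starting material
6 | 3-butanoyl-2,6-dihydroxy-4-methoxy-5-methylbenzaldehyde | CCCC(=O)c1c(OC)c(C)c(O)c(C=O)c1O | intermediate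
7 | 2,6-bis(benzyloxy)-3-butanoyl-4-methoxy-5-methylbenzaldehyde | CCCC(=O)c1c(OC)c(C)c(OCc2ccccc2)c(C=O)c1OCc1ccccc1 | intermediate
8 | 5-{[2,6-bis(benzyloxy)-3-butanoyl-4-methoxy-5-methylphenyl]methylidene}-2,2-dimethyl-1,3-dioxane-4,6-dione | CCCC(=O)c1c(OC)c(C)c(OCc2ccccc2)c(C=C2C(=O)OC(C)(C)OC2=O)c1OCc1ccccc1 | intermediate
9 | 5-{[2,6-bis(benzyloxy)-3-butanoyl-4-methoxy-5-methylphenyl]methyl}-2,2-dimethyl-1,3-dioxane-4,6-dione | CCCC(=O)c1c(OC)c(C)c(OCc2ccccc2)c(CC2C(=O)OC(C)(C)OC2=O)c1OCc1ccccc1 | intermediate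
10 | 3-[2,6-bis(benzyloxy)-3-butanoyl-4-methoxy-5-methylphenyl]propanoic acid | CCCC(=O)c1c(OC)c(C)c(OCc2ccccc2)c(CCC(=O)O)c1OCc1ccccc1 | intermediate
11 | 3-[2,6-bis(benzyloxy)-3-butanoyl-4-methoxy-5-methylphenyl]propanoyl chloride | CCCC(=O)c1c(OC)c(C)c(OCc2ccccc2)c(CCC(=O)Cl)c1OCc1ccccc1 | intermediate
12 | benzyl alcohol | OCc1ccccc1 | starting material
13 | trichloroethylene | ClC=C(Cl)Cl | starting material
14 | (E)-benzyl 1,2-dichlorovinyl ether | Cl/C=C(/Cl)OCc1ccccc1 | intermediate
15 | lithium (benzyloxy)ethynide | [Li]C#COCc1ccccc1 | intermediate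
16 | (benzyloxy)ethyne | C#COCc1ccccc1 | intermediate
17 | 3-[2,6-bis(benzyloxy)-3-butanoyl-4-methoxy-5-methylphenyl]prop-1-en-1-one (arylmethylketene) | CCCC(=O)c1c(OC)c(C)c(OCc2ccccc2)c(CC=C=O)c1OCc1ccccc1 | intermediate
18 | rac-3-(benzyloxy)-4-{[2,6-bis(benzyloxy)-3-butanoyl-4-methoxy-5-methylphenyl]methyl}cyclobut-2-en-1-one | O=C1C=C(OCc2ccccc2)C1Cc1c(OCc2ccccc2)c(C)c(OC)c(C(=O)CCC)c1OCc1ccccc1 | intermediate
19 | ethyl acetate | CCOC(C)=O | starting material
20 | lithium 1,1-dibromoprop-1-en-2-olate | CC([O-])=C(Br)Br.[Li+] | intermediate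
21 | lithium prop-1-yn-1-olate | CC#C[O-].[Li+] | intermediate
22 | triisopropyl(prop-1-yn-1-yloxy)silane | CC#CO[Si](C(C)C)(C(C)C)C(C)C | intermediate
23 | (3Z)-3-(benzyloxy)-5-[2,6-bis(benzyloxy)-3-butanoyl-4-methoxy-5-methylphenyl]penta-1,3-dien-1-one (vinylketene) | O=C=C/C(OCc1ccccc1)=C/Cc1c(OCc2ccccc2)c(C)c(OC)c(C(=O)CCC)c1OCc1ccccc1 | intermediate
24 | rac-4-{(1Z)-1-(benzyloxy)-3-[2,6-bis(benzyloxy)-3-butanoyl-4-methoxy-5-methylphenyl]prop-1-en-1-yl}-2-methyl-3-(triisopropylsilyloxy)cyclobut-2-en-1-one | O=C1C(C)=C(O[Si](C(C)C)(C(C)C)C(C)C)C1/C(OCc1ccccc1)=C/Cc1c(OCc2ccccc2)c(C)c(OC)c(C(=O)CCC)c1OCc1ccccc1 | intermediate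
25 | (3E,5Z)-5-(benzyloxy)-7-[2,6-bis(benzyloxy)-3-butanoyl-4-methoxy-5-methylphenyl]-2-methyl-3-(triisopropylsilyloxy)hepta-1,3,5-trien-1-one (dienylketene) | O=C=C(C)/C(O[Si](C(C)C)(C(C)C)C(C)C)=C\C(OCc1ccccc1)=C\Cc1c(OCc2ccccc2)c(C)c(OC)c(C(=O)CCC)c1OCc1ccccc1 | intermediate
26 | 1-[2,4-bis(benzyloxy)-3-{[6-(benzyloxy)-2-hydroxy-3-methyl-4-(triisopropylsilyloxy)phenyl]methyl}-6-methoxy-5-methylphenyl]butan-1-one | Cc1c(O)c(Cc2c(OCc3ccccc3)c(C)c(OC)c(C(=O)CCC)c2OCc2ccccc2)c(OCc2ccccc2)cc1O[Si](C(C)C)(C(C)C)C(C)C | intermediate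
27 | 1-[2,4-bis(benzyloxy)-3-{[6-(benzyloxy)-2,4-dihydroxy-3-methylphenyl]methyl}-6-methoxy-5-methylphenyl]butan-1-one | Cc1c(O)c(Cc2c(OCc3ccccc3)c(C)c(OC)c(C(=O)CCC)c2OCc2ccccc2)c(OCc2ccccc2)cc1O | intermediate
28 | 1-[2,4-dihydroxy-6-methoxy-5-methyl-3-[(2,4,6-trihydroxy-3-methylphenyl)methyl]phenyl]butan-1-one | Cc1c(O)c(Cc2c(O)c(C)c(OC)c(C(=O)CCC)c2O)c(O)cc1O | intermediate
29 | 1-[3-[(3-butanoyl-2,4,6-trihydroxy-5-methylphenyl)methyl]-2,4-dihydroxy-6-methoxy-5-methylphenyl]butan-1-one | CCCC(=O)c1c(O)c(C)c(O)c(Cc2c(O)c(C)c(OC)c(C(=O)CCC)c2O)c1O | target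

**Step count**
Total: 13 steps. Longest linear sequence: 11 steps (steps 1–6, 8, 10–13); steps 7 and 9 are one-step side branches.

**Steps most likely to fail**

1. Step 10. The donor-substituted cyclobutenone may open too slowly, so that decomposition of the siloxyalkyne or acylation of the product phenol by the vinylketene consumes the material before ring A forms.
Fallback (sets out from 7 and 1, returns at 28): aldehyde 7 would be reduced with NaBH4 in MeOH–THF at 0 °C, the di-ortho-substituted ketone reacting far more slowly, to [2,6-bis(benzyloxy)-3-butanoyl-4-methoxy-5-methylphenyl]methanol F1. F1 would be ionised with catalytic TsOH in MeCN in the presence of excess 1, so that the alkoxy-stabilised benzylic cation alkylates one of the two equivalent free carbons of the triol (Friedel–Crafts benzylation), giving 1-[2,4-bis(benzyloxy)-6-methoxy-5-methyl-3-[(2,4,6-trihydroxy-3-methylphenyl)methyl]phenyl]butan-1-one F2. Hydrogenolysis (H2, 10% Pd/C) would then give 28.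

2. Step 8. The aldoketene may dimerise, and the heat-sensitive benzyl ynol ether may rearrange or add HCl, faster than the two combine; the acid chloride may also lactonise with loss of benzyl chloride.
Fallback (sets out from 11, returns at 27): 11 would be treated with Et3N and commercial ethoxyethyne, a robust ketenophile usable in large excess, to give rac-4-{[2,6-bis(benzyloxy)-3-butanoyl-4-methoxy-5-methylphenyl]methyl}-3-ethoxycyclobut-2-en-1-one F3. Dilute aqueous HCl in THF would hydrolyse the vinylogous ester to the 2-substituted cyclobutane-1,3-dione, present as its enol 2-{[2,6-bis(benzyloxy)-3-butanoyl-4-methoxy-5-methylphenyl]methyl}-3-hydroxycyclobut-2-en-1-one F4. O-Benzylation with BnBr and Ag2O in CH2Cl2 would give 3-(benzyloxy)-2-{[2,6-bis(benzyloxy)-3-butanoyl-4-methoxy-5-methylphenyl]methyl}cyclobut-2-en-1-one F5. Benzannulation of this 2,3-disubstituted cyclobutenone with 22 (toluene, 110 °C) would give the silyl isomer 1-[2,4-bis(benzyloxy)-3-{[6-(benzyloxy)-4-hydroxy-3-methyl-2-(triisopropylsilyloxy)phenyl]methyl}-6-methoxy-5-methylphenyl]butan-1-one F6. Desilylation with Bu4NF and AcOH would give 27, because both hydroxyls flanking the methyl group are then free.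

3. Step 13. Under hot Lewis acid the methylene bridge may cleave and scramble by retro-Friedel–Crafts reaction, phenols may be O-acylated without migration to carbon, or the methyl ether may be lost.
Fallback (sets out from 28, returns at 29): Houben–Hoesch reaction of 28 with butanenitrile, ZnCl2 and HCl gas in Et2O at 0 °C would give 1-[3-({2,4-dihydroxy-3-butanoyl-6-methoxy-5-methylphenyl}methyl)-2,4,6-trihydroxy-5-methylphenyl]butan-1-iminium chloride F7 at low temperature. Hydrolysis in water at 90 °C would then give 29.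

**Further compounds**
F1 | step 10 | [2,6-bis(benzyloxy)-3-butanoyl-4-methoxy-5-methylphenyl]methanol | CCCC(=O)c1c(OC)c(C)c(OCc2ccccc2)c(CO)c1OCc1ccccc1
F2 | step 10 | 1-[2,4-bis(benzyloxy)-6-methoxy-5-methyl-3-[(2,4,6-trihydroxy-3-methylphenyl)methyl]phenyl]butan-1-one | Cc1c(O)c(Cc2c(OCc3ccccc3)c(C)c(OC)c(C(=O)CCC)c2OCc2ccccc2)c(O)cc1O
F3 | step 8 | rac-4-{[2,6-bis(benzyloxy)-3-butanoyl-4-methoxy-5-methylphenyl]methyl}-3-ethoxycyclobut-2-en-1-one | O=C1C=C(OCC)C1Cc1c(OCc2ccccc2)c(C)c(OC)c(C(=O)CCC)c1OCc1ccccc1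
F4 | step 8 | 2-{[2,6-bis(benzyloxy)-3-butanoyl-4-methoxy-5-methylphenyl]methyl}-3-hydroxycyclobut-2-en-1-one | O=C1CC(O)=C1Cc1c(OCc2ccccc2)c(C)c(OC)c(C(=O)CCC)c1OCc1ccccc1
F5 | step 8 | 3-(benzyloxy)-2-{[2,6-bis(benzyloxy)-3-butanoyl-4-methoxy-5-methylphenyl]methyl}cyclobut-2-en-1-one | O=C1CC(OCc2ccccc2)=C1Cc1c(OCc2ccccc2)c(C)c(OC)c(C(=O)CCC)c1OCc1ccccc1
F6 | step 8 | 1-[2,4-bis(benzyloxy)-3-{[6-(benzyloxy)-4-hydroxy-3-methyl-2-(triisopropylsilyloxy)phenyl]methyl}-6-methoxy-5-methylphenyl]butan-1-one | Cc1c(O)cc(OCc2ccccc2)c(Cc2c(OCc3ccccc3)c(C)c(OC)c(C(=O)CCC)c2OCc2ccccc2)c1O[Si](C(C)C)(C(C)C)C(C)C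
F7 | step 13 | 1-[3-({2,4-dihydroxy-3-butanoyl-6-methoxy-5-methylphenyl}methyl)-2,4,6-trihydroxy-5-methylphenyl]butan-1-iminium chloride | CCCC(=[NH2+])c1c(O)c(C)c(O)c(Cc2c(O)c(C)c(OC)c(C(=O)CCC)c2O)c1O.[Cl-]
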